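The symmetrical dimer is taken apart unsymmetrically. One bibenzyl half (rings A′ and B′) is finished first, and the second ring A is grown on the bridge carbon. A cyclobutenone carrying the 2-arylethyl chain on its β-carbon and the bridge CH2–Ar′ on its sp3 carbon is heated with (triisopropylsilyloxy)ethyne. In one operation the ring A bonds C3–C4 and C5–C6 are made and C2–C3 is reclosed. The step exploits the 1,2,3,5-pattern of ring A: the chain at C1 and the bridge at C2 are neighbours, and the oxygens at C3 and C5 stand meta to each other. The ketene oxygen emerges as free C3–OH and the alkyne oxygen as C5–OSi, so both are differentiated at once.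

Key step: step 14

Remark on labels: ring A is numbered C1 (CH2CH2 chain), C2 (bridge CH2), C3 (OMe), C5 (OH), and primed rings belong to the half made first. Ar = 4-(benzyloxy)-3-methoxyphenyl. Ar′ = 4-(benzyloxy)-2-(2-Ar-ethyl)-6-methoxyphenyl.
Remark on the chemistry: the target has no stereocentre. All four-membered-ring intermediates are racemic and lose their stereocentre on aromatisation. The benzannulation product carries three benzyl ethers (rings B and B′, and C5′ of ring A′). All six starting materials are assumed to be catalogue chemicals.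

Step 1
Reactants: 1 methyl 2,4-dihydroxy-6-methylbenzoate (methyl orsellinate)
Product: 2 methyl 4-(benzyloxy)-2-hydroxy-6-methylbenzoate
Conditions: BnBr (1.05 equiv), K2CO3, acetone, reflux
Reagents that add atoms: benzyl bromide, BrCc1ccccc1
Why: Williamson etherification; the C2 hydroxyl is hydrogen-bonded to the ester carbonyl, so only the free C4 hydroxyl (the future C5′ oxygen) should be alkylated.

Step 2
Reactants: 2 methyl 4-(benzyloxy)-2-hydroxy-6-methylbenzoate
Product: 3 methyl 4-(benzyloxy)-2-methoxy-6-methylbenzoate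
Conditions: MeI (excess), K2CO3, DMF, 50 °C
Reagents that add atoms: iodomethane, CI
Why: Williamson methylation of the remaining chelated phenol fixes OMe ortho and OBn para to the ester carbon (the future bridge position C2′), so no electrophilic substitution of uncertain regiochemistry is needed.

Step 3
Reactants: 4 [4-(benzyloxy)-3-methoxyphenyl]methanol
Product: 5 4-(benzyloxy)-3-methoxybenzyl bromide
Conditions: PBr3 (0.4 equiv), Et2O, 0 °C; used at once
Reagents that add atoms: phosphorus tribromide, BrP(Br)Br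
Why: Nucleophilic substitution of an activated benzylic alcohol through its phosphite ester, a standard conversion that leaves aryl ethers untouched.

Step 4
Reactants: 3 methyl 4-(benzyloxy)-2-methoxy-6-methylbenzoate; 5 4-(benzyloxy)-3-methoxybenzyl bromide
Product: 7 methyl 4-(benzyloxy)-2-{2-[4-(benzyloxy)-3-methoxyphenyl]ethyl}-6-methoxybenzoate, via benzylic organolithium 6 (not isolated)
Conditions: LiN(i-Pr)2 (LDA, 1.1 equiv), THF, −78 °C; then 5, −78 → 0 °C
Reagents that add atoms: none
Why: Lateral lithiation of an ortho-toluate and SN2 alkylation with a benzylic bromide make the CH2–CH2 link directly, so no stilbene has to be hydrogenated in the presence of benzyl ethers.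

Step 5
Reactants: 7 methyl 4-(benzyloxy)-2-{2-[4-(benzyloxy)-3-methoxyphenyl]ethyl}-6-methoxybenzoate
Product: 8 Ar′-methanol
Conditions: LiAlH4, THF, 0 °C → rt; aqueous NaOH work-up
Reagents that add atoms: none
Why: Hydride reduction of a hindered benzoate to the benzylic alcohol; benzyl and methyl aryl ethers are inert.

Step 6
Reactants: 8 Ar′-methanol
Product: 9 Ar′-carbaldehyde
Conditions: MnO2 (excess), CH2Cl2, rt
Reagents that add atoms: none
Why: Selective benzylic oxidation with activated MnO2, which is fast for electron-rich benzylic alcohols and stops at the aldehyde.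

Step 7
Reactants: 9 Ar′-carbaldehyde; 10 2,2-dimethyl-1,3-dioxane-4,6-dione (Meldrum's acid)
Product: 13 3-Ar′-propanoic acid, via arylidene Meldrum's acid 11 (not isolated), via benzyl Meldrum's acid 12 (not isolated)
Conditions: 10 (1.1 equiv), HCO2H–Et3N (5:2), 95–100 °C; dilute aq. HCl work-up
Reagents that add atoms: water, O
Why: One-pot Knoevenagel condensation, conjugate hydride transfer from formate and hydrolysis–decarboxylation should give the 3-arylpropanoic acid without H2 and palladium, so the benzyl ethers stay in place.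

Step 8
Reactants: 13 3-Ar′-propanoic acid; 14 ethoxyethyne
Product: 17 rac-3-ethoxy-4-(Ar′-methyl)cyclobut-2-en-1-one, via acid chloride 15 (not isolated), via monoalkylketene 16 (not isolated)
Conditions: (COCl)2, cat. DMF, CH2Cl2, 0 °C → rt, concentrate; then 14 (4 equiv), Et3N (1.5 equiv, slow addition), Et2O–hexane, 0 °C → rt
Reagents that add atoms: none
Why: Dehydrochlorination gives the ketene, and in its thermal [2+2] cycloaddition with the ynol ether the nucleophilic CH terminus bonds to the ketene carbonyl carbon, giving the racemic 4-substituted 3-ethoxycyclobutenone; both ortho positions of ring A′ are blocked, so no indanone can form.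

Step 9
Reactants: 18 2-(4-hydroxy-3-methoxyphenyl)ethanol (homovanillyl alcohol)
Product: 19 2-[4-(benzyloxy)-3-methoxyphenyl]ethanol
Conditions: BnBr, K2CO3, acetone, reflux
Reagents that add atoms: benzyl bromide, BrCc1ccccc1
Why: Williamson etherification; carbonate deprotonates only the phenol, so the primary alcohol is not alkylated.

Step 10
Reactants: 19 2-[4-(benzyloxy)-3-methoxyphenyl]ethanol
Product: 20 1-(benzyloxy)-4-(2-bromoethyl)-2-methoxybenzene
Conditions: CBr4, PPh3, CH2Cl2, 0 °C
Reagents that add atoms: carbon tetrabromide, BrC(Br)(Br)Br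
Why: Appel bromination of a primary alcohol under neutral conditions.

Step 11
Reactants: 20 1-(benzyloxy)-4-(2-bromoethyl)-2-methoxybenzene; 17 rac-3-ethoxy-4-(Ar′-methyl)cyclobut-2-en-1-one
Product: 24 rac-4-(Ar′-methyl)-3-(2-Ar-ethyl)cyclobut-2-en-1-one, via Grignard reagent 21 (not isolated), via organocerium reagent 22 (not isolated), via tertiary cyclobutenol 23 (not isolated)
Conditions: 20 (1.5 equiv), Mg, THF; anhydrous CeCl3, THF, −78 °C; then 17, −78 → −40 °C; then dilute aq. HCl, THF, 0 °C → rt
Reagents that add atoms: water, O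
Why: 1,2-Addition of a weakly basic organocerium reagent to the vinylogous ester is followed by acid-promoted alkylative carbonyl transposition of the Stork–Danheiser type (ionisation of the tertiary alcohol, hydration of the ethoxy-stabilised cation, loss of ethanol), which puts the chain on the β-carbon and leaves the bridge substituent on the sp3 carbon, whose configuration is irrelevant.

Step 12
Reactants: 25 ethynyl(trimethyl)silane
Product: 28 1-(triisopropylsilyloxy)-2-(trimethylsilyl)ethyne, via lithium acetylide 26 (not isolated), via lithium ynolate 27 (not isolated)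
Conditions: n-BuLi, THF, −78 °C; added to t-BuOOLi (from anhydrous t-BuOOH and LiN(SiMe3)2, THF, −78 °C), → 0 °C; then i-Pr3SiOTf, −78 → 0 °C
Reagents that add atoms: tert-butyl hydroperoxide, CC(C)(C)OO; triisopropylsilyl trifluoromethanesulfonate, CC(C)[Si](OS(=O)(=O)C(F)(F)F)(C(C)C)C(C)C
Why: Oxygenation of an alkynyllithium by lithium tert-butyl peroxide (substitution at peroxide oxygen) gives the ynolate, and the bulky, hard silyl triflate should silylate it on oxygen because the carbon terminus is shielded by SiMe3, following the standard ynolate route to triisopropylsilyl ynol ethers.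

Step 13
Reactants: 28 1-(triisopropylsilyloxy)-2-(trimethylsilyl)ethyne
Product: 29 (triisopropylsilyloxy)ethyne
Conditions: K2CO3 (0.2 equiv), MeOH, 0 °C, short contact; pentane extraction
Reagents that add atoms: none
Why: Base-catalysed protodesilylation of an alkynylsilane; methoxide should attack the small SiMe3 group far faster than the hindered Si(i-Pr)3 group, and an electron-rich ynol ether does not add methanol under basic conditions.

Step 14
Reactants: 24 rac-4-(Ar′-methyl)-3-(2-Ar-ethyl)cyclobut-2-en-1-one; 29 (triisopropylsilyloxy)ethyne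
Product: 34 2-(Ar′-methyl)-3-(2-Ar-ethyl)-5-(triisopropylsilyloxy)phenol (ring A as C3 phenol and C5 silyl ether), via vinylketene 30 (not isolated), via 4-vinylcyclobutenone 31 (not isolated), via dienylketene 32 (not isolated), via cyclohexadienone 33 (not isolated)
Conditions: 29 (2–3 equiv), toluene (0.3 mol/L), sealed tube, 80 °C, then 110 °C
Reagents that add atoms: none
Why: This is a Danheiser benzannulation of a cyclobutenone with a siloxyalkyne, a known pericyclic cascade that starts with conrotatory four-electron opening of 24, the arylmethyl group on the sp3 carbon turning outward, to give (E)-vinylketene 30. The polarised ynol ether then adds across the ketene C=C in a [2+2] sense, its nucleophilic CH carbon attacking the ketene carbonyl carbon, which forms C3–C4 and C5–C6 and gives 31. A second, reversible four-electron opening gives dienylketene 32, and ring A is closed by a disrotatory six-electron electrocyclisation joining C2 to C3, after which dienone 33 tautomerises to phenol 34. No stereocentre is created, and the racemic centre of 24 is erased on aromatisation. The only selectivity required is the orientation of the [2+2] step, which the donor oxygen of 29 dictates, so the two oxygens end up meta, the free OH lies next to the bridge and the C5 oxygen stays silylated. An excess of 29 should keep the vinylketene from dimerising or acylating the phenol formed, and benzyl ethers, methyl ethers and the silyl ether are inert to neutral thermolysis.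

Step 15
Reactants: 34 2-(Ar′-methyl)-3-(2-Ar-ethyl)-5-(triisopropylsilyloxy)phenol
Product: 35 methyl ether of 34 (ring A: C3–OMe, C5–OSi(i-Pr)3)
Conditions: MeI, K2CO3, dry acetone, 40 °C
Reagents that add atoms: iodomethane, CI
Why: Williamson methylation of the only free phenol; the hindered silyl ether keeps the C5 oxygen masked under mild carbonate conditions.

Step 16
Reactants: 35 methyl ether of 34
Product: 36 tribenzyl ether of the target (ring A: C3–OMe, C5–OH)
Conditions: Bu4NF, AcOH (1:1), THF, 0 °C
Reagents that add atoms: none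
Why: Fluoride-induced cleavage of an aryl silyl ether, with acetic acid buffering the phenoxide; benzyl and methyl ethers are unaffected.

Step 17
Reactants: 36 tribenzyl ether of the target
Product: 37 CNP0079383.0 (C2,C2′-methylene-bridged dimer of 3,4′-dihydroxy-5,3′-dimethoxybibenzyl)
Conditions: H2 (1 atm), Pd/C, EtOAc–MeOH, rt
Reagents that add atoms: none
Why: Catalytic hydrogenolysis of the three benzyl aryl ethers; the methyl ethers, the diarylmethane bridge and the CH2CH2 links are inert under these conditions.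

Compound list
1 | methyl 2,4-dihydroxy-6-methylbenzoate | COC(=O)c1c(C)cc(O)cc1O | starting material
2 | methyl 4-(benzyloxy)-2-hydroxy-6-methylbenzoate | COC(=O)c1c(C)cc(OCc2ccccc2)cc1O | intermediate
3 | methyl 4-(benzyloxy)-2-methoxy-6-methylbenzoate | COC(=O)c1c(C)cc(OCc2ccccc2)cc1OC | intermediate
4 | [4-(benzyloxy)-3-methoxyphenyl]methanol | COc1cc(CO)ccc1OCc1ccccc1 | starting material
5 | 4-(benzyloxy)-3-methoxybenzyl bromide | COc1cc(CBr)ccc1OCc1ccccc1 | intermediate
6 | benzylic organolithium from 3 | COC(=O)c1c(C[Li])cc(OCc2ccccc2)cc1OC | intermediate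
7 | methyl 4-(benzyloxy)-2-{2-[4-(benzyloxy)-3-methoxyphenyl]ethyl}-6-methoxybenzoate | COC(=O)c1c(CCc2ccc(OCc3ccccc3)c(OC)c2)cc(OCc2ccccc2)cc1OC | intermediate
8 | Ar′-methanol | OCc1c(CCc2ccc(OCc3ccccc3)c(OC)c2)cc(OCc2ccccc2)cc1OC | intermediate
9 | Ar′-carbaldehyde | O=Cc1c(CCc2ccc(OCc3ccccc3)c(OC)c2)cc(OCc2ccccc2)cc1OC | intermediate
10 | 2,2-dimethyl-1,3-dioxane-4,6-dione | CC1(C)OC(=O)CC(=O)O1 | starting material
11 | 5-(Ar′-methylidene) Meldrum's acid | CC1(C)OC(=O)C(=Cc2c(CCc3ccc(OCc4ccccc4)c(OC)c3)cc(OCc3ccccc3)cc2OC)C(=O)O1 | intermediate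
12 | 5-(Ar′-methyl) Meldrum's acid | CC1(C)OC(=O)C(Cc2c(CCc3ccc(OCc4ccccc4)c(OC)c3)cc(OCc3ccccc3)cc2OC)C(=O)O1 | intermediate
13 | 3-Ar′-propanoic acid | OC(=O)CCc1c(CCc2ccc(OCc3ccccc3)c(OC)c2)cc(OCc2ccccc2)cc1OC | intermediate
14 | ethoxyethyne | CCOC#C | starting material
15 | 3-Ar′-propanoyl chloride | ClC(=O)CCc1c(CCc2ccc(OCc3ccccc3)c(OC)c2)cc(OCc2ccccc2)cc1OC | intermediate
16 | (Ar′-methyl)ketene | O=C=CCc1c(CCc2ccc(OCc3ccccc3)c(OC)c2)cc(OCc2ccccc2)cc1OC | intermediate
17 | rac-3-ethoxy-4-(Ar′-methyl)cyclobut-2-en-1-one | CCOC1=CC(=O)C1Cc1c(CCc2ccc(OCc3ccccc3)c(OC)c2)cc(OCc2ccccc2)cc1OC | intermediate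
18 | 2-(4-hydroxy-3-methoxyphenyl)ethanol | COc1cc(CCO)ccc1O | starting material
19 | 2-[4-(benzyloxy)-3-methoxyphenyl]ethanol | COc1cc(CCO)ccc1OCc1ccccc1 | intermediate
20 | 1-(benzyloxy)-4-(2-bromoethyl)-2-methoxybenzene | COc1cc(CCBr)ccc1OCc1ccccc1 | intermediate
21 | 2-Ar-ethylmagnesium bromide | COc1cc(CC[Mg]Br)ccc1OCc1ccccc1 | intermediate
22 | 2-Ar-ethylcerium dichloride | COc1cc(CC[Ce](Cl)Cl)ccc1OCc1ccccc1 | intermediate
23 | 3-ethoxy-4-(Ar′-methyl)-1-(2-Ar-ethyl)cyclobut-2-en-1-ol (racemic, diastereomer mixture) | CCOC1=CC(O)(CCc2ccc(OCc3ccccc3)c(OC)c2)C1Cc1c(CCc2ccc(OCc3ccccc3)c(OC)c2)cc(OCc2ccccc2)cc1OC | intermediate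
24 | rac-4-(Ar′-methyl)-3-(2-Ar-ethyl)cyclobut-2-en-1-one | O=C1C=C(CCc2ccc(OCc3ccccc3)c(OC)c2)C1Cc1c(CCc2ccc(OCc3ccccc3)c(OC)c2)cc(OCc2ccccc2)cc1OC | intermediate
25 | ethynyl(trimethyl)silane | C[Si](C)(C)C#C | starting material
26 | lithium (trimethylsilyl)acetylide | C[Si](C)(C)C#C[Li] | intermediate
27 | lithium (trimethylsilyl)ethynolate | C[Si](C)(C)C#CO[Li] | intermediate
28 | 1-(triisopropylsilyloxy)-2-(trimethylsilyl)ethyne | C[Si](C)(C)C#CO[Si](C(C)C)(C(C)C)C(C)C | intermediate
29 | (triisopropylsilyloxy)ethyne | C#CO[Si](C(C)C)(C(C)C)C(C)C | intermediate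
30 | (E)-vinylketene from 24 | O=C=C/C(CCc1ccc(OCc2ccccc2)c(OC)c1)=C/Cc1c(CCc2ccc(OCc3ccccc3)c(OC)c2)cc(OCc2ccccc2)cc1OC | intermediate
31 | rac-3-(triisopropylsilyloxy)-4-vinylcyclobutenone adduct | O=C1C=C(O[Si](C(C)C)(C(C)C)C(C)C)C1/C(CCc1ccc(OCc2ccccc2)c(OC)c1)=C/Cc1c(CCc2ccc(OCc3ccccc3)c(OC)c2)cc(OCc2ccccc2)cc1OC | intermediate
32 | dienylketene (ketenyl and vinyl groups cis on the central double bond) | O=C=C/C(O[Si](C(C)C)(C(C)C)C(C)C)=C\C(CCc1ccc(OCc2ccccc2)c(OC)c1)=C\Cc1c(CCc2ccc(OCc3ccccc3)c(OC)c2)cc(OCc2ccccc2)cc1OC | intermediate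
33 | rac-cyclohexa-2,4-dienone tautomer of 34 | O=C1C=C(O[Si](C(C)C)(C(C)C)C(C)C)C=C(CCc2ccc(OCc3ccccc3)c(OC)c2)C1Cc1c(CCc2ccc(OCc3ccccc3)c(OC)c2)cc(OCc2ccccc2)cc1OC | intermediate
34 | 2-(Ar′-methyl)-3-(2-Ar-ethyl)-5-(triisopropylsilyloxy)phenol | Oc1cc(O[Si](C(C)C)(C(C)C)C(C)C)cc(CCc2ccc(OCc3ccccc3)c(OC)c2)c1Cc1c(CCc2ccc(OCc3ccccc3)c(OC)c2)cc(OCc2ccccc2)cc1OC | intermediate
35 | methyl ether of 34 | COc1cc(O[Si](C(C)C)(C(C)C)C(C)C)cc(CCc2ccc(OCc3ccccc3)c(OC)c2)c1Cc1c(CCc2ccc(OCc3ccccc3)c(OC)c2)cc(OCc2ccccc2)cc1OC | intermediate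
36 | tribenzyl ether of the target | COc1cc(O)cc(CCc2ccc(OCc3ccccc3)c(OC)c2)c1Cc1c(CCc2ccc(OCc3ccccc3)c(OC)c2)cc(OCc2ccccc2)cc1OC | intermediate
37 | CNP0079383.0 | COc1cc(CCc2cc(O)cc(OC)c2Cc2c(CCc3ccc(O)c(OC)c3)cc(O)cc2OC)ccc1O | target

Total step count: 17. Longest linear sequence: 12 steps (1, 2, 4, 5, 6, 7, 8, 11, 14, 15, 16, 17).

Steps most likely to fail

Step 14. The vinylketene may be consumed by dimerisation or by acylating the phenol already formed. The ynol ether may drift to a silylketene by oxygen-to-carbon silyl shift, or the cascade may stall before the six-electron closure. The fallback joins two preformed rings A instead of building one, and sets out from 7 and 9. Ester 7 is saponified (KOH, aq. DMSO, 100 °C) to the benzoic acid F1. Transition-metal-free decarboxylative iodination (I2, K3PO4, MeCN, 100 °C) should then give the aryl iodide F2, with the halogen exactly at C2. Halogen–lithium exchange (n-BuLi, THF, −78 °C) gives the aryllithium F3, which adds to aldehyde 9 to give the diarylmethanol F4. Ionic reduction (Et3SiH, CF3CO2H, CH2Cl2, 0 °C) gives the tetrabenzyl ether F5, and hydrogenolysis (H2, Pd/C) comes back to the route at 37.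

Step 8. The monoalkylketene may dimerise or oligomerise faster than it meets the volatile ynol ether, and the ynol ether may be lost to hydrogen chloride. The fallback replaces the ketene by a keteniminium ion and also makes step 11 unnecessary. It sets out from 13 and 5. Acid 13 is coupled with dimethylamine (carbodiimide, CH2Cl2) to the N,N-dimethylamide F6. Bromide 5 is alkylated with lithiated 1-(trimethylsilyl)propyne to the silylated butyne F7, and K2CO3/MeOH gives the terminal alkyne F8. (CF3SO2)2O and 2,4,6-collidine in 1,2-dichloroethane convert F6 into the keteniminium triflate F9. Its [2+2] cycloaddition with F8 (alkyne CH to the iminium carbon) gives the cyclobuteniminium triflate F10, and hydrolysis with aq. NaHCO3 comes back to the route at 24.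

Step 13. Methanolysis may not stop at the carbon–silicon bond, with loss of the oxygen-bound silyl group or addition of methanol to the ynol ether, and the volatile product may be lost on concentration. The fallback carries the blocking group through the annulation, and sets out from 28 and 24. Thermolysis of 24 with 28 under the conditions of step 14 should give the C4-silylated phenol F11. Ipso-protodesilylation of this doubly oxygen-activated arylsilane (CF3CO2H, CH2Cl2, 0 °C) comes back to the route at 34.

Further compounds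
F1 | step 14 | 4-(benzyloxy)-2-(2-Ar-ethyl)-6-methoxybenzoic acid | OC(=O)c1c(CCc2ccc(OCc3ccccc3)c(OC)c2)cc(OCc2ccccc2)cc1OC
F2 | step 14 | Ar′ iodide | Ic1c(CCc2ccc(OCc3ccccc3)c(OC)c2)cc(OCc2ccccc2)cc1OC
F3 | step 14 | Ar′-lithium | [Li]c1c(CCc2ccc(OCc3ccccc3)c(OC)c2)cc(OCc2ccccc2)cc1OC
F4 | step 14 | bis(Ar′)methanol | OC(c1c(CCc2ccc(OCc3ccccc3)c(OC)c2)cc(OCc2ccccc2)cc1OC)c1c(CCc2ccc(OCc3ccccc3)c(OC)c2)cc(OCc2ccccc2)cc1OC
F5 | step 14 | bis(Ar′)methane (tetrabenzyl ether of the target) | C(c1c(CCc2ccc(OCc3ccccc3)c(OC)c2)cc(OCc2ccccc2)cc1OC)c1c(CCc2ccc(OCc3ccccc3)c(OC)c2)cc(OCc2ccccc2)cc1OC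
F6 | step 8 | N,N-dimethyl-3-Ar′-propanamide | CN(C)C(=O)CCc1c(CCc2ccc(OCc3ccccc3)c(OC)c2)cc(OCc2ccccc2)cc1OC
F7 | step 8 | 4-Ar-1-(trimethylsilyl)but-1-yne | C[Si](C)(C)C#CCCc1ccc(OCc2ccccc2)c(OC)c1
F8 | step 8 | 4-Ar-but-1-yne | C#CCCc1ccc(OCc2ccccc2)c(OC)c1
F9 | step 8 | N,N-dimethyl keteniminium triflate from F6 | C[N+](C)=C=CCc1c(CCc2ccc(OCc3ccccc3)c(OC)c2)cc(OCc2ccccc2)cc1OC.[O-]S(=O)(=O)C(F)(F)F
F10 | step 8 | rac-cyclobuteniminium triflate corresponding to 24 | C[N+](C)=C1C=C(CCc2ccc(OCc3ccccc3)c(OC)c2)C1Cc1c(CCc2ccc(OCc3ccccc3)c(OC)c2)cc(OCc2ccccc2)cc1OC.[O-]S(=O)(=O)C(F)(F)F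
F11 | step 13 | C4-(trimethylsilyl) derivative of 34 | Oc1c([Si](C)(C)C)c(O[Si](C(C)C)(C(C)C)C(C)C)cc(CCc2ccc(OCc3ccccc3)c(OC)c2)c1Cc1c(CCc2ccc(OCc3ccccc3)c(OC)c2)cc(OCc2ccccc2)cc1OC
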